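**Plan**
- The target is tricin whose ring B 4'-oxygen carries an erythro guaiacylglyceryl unit, (αR,βS), with an (E)-p-coumarate on the γ-oxygen.
- Enabling feature: in ring C, carbonyl carbon C4 is bonded only to C4a of ring A and to C3. C3–C2 is a two-carbon unit whose C2 holds ring B, and O1 sits on C8a next to C4a. Ring C therefore equals an ortho-iodophenol plus one CO plus an arylalkyne.
- Cuts, in order: five Si–O bonds; C4a–C4, C4–C3 and O1–C2 (ring C); the γ-ester C–O bond; Cα–Cβ (aldol); the ring B–alkyne bond; the aryl-O–CH2 bond.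
- Forward: ring B is etherified and ethynylated first, the aldol brings in the guaiacyl ring, and the coumarate is attached. Ring C then closes last, between ring A and the finished side chain. All four benzene rings are bought.
- Stereochemistry: an (R)-4-benzyloxazolidinone boron aldol fixes Cβ and gives the syn (threo) pair. A Mitsunobu inversion at Cα converts it into the anti (erythro) pair. The E-alkene comes with p-coumaric acid.

Key step: step 15

Remark: α, β and γ are the glyceryl carbons counted from the guaiacyl ring. The target SMILES decodes as (αR,βS), which is anti in the zigzag drawing and therefore erythro. TBS = tert-butyldimethylsilyl.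

Step 1
Reactants: 1 vanillin
Product: 2 4-(TBS-oxy)-3-methoxybenzaldehyde
Conditions: TBSCl, imidazole, DMF, 23 °C
Reagents that add atoms: tert-butyldimethylsilyl chloride, CC(C)(C)[Si](C)(C)Cl
Why: Imidazole-promoted silylation of a phenol leaves the aldehyde untouched and installs a group that falls in the final fluoride step together with all the others.

Step 2
Reactants: 3 4-bromo-2,6-dimethoxyphenol
Product: 4 ethyl 2-(4-bromo-2,6-dimethoxyphenoxy)acetate
Conditions: BrCH2CO2Et, K2CO3, acetone, reflux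
Reagents that add atoms: ethyl bromoacetate, CCOC(=O)CBr
Why: Williamson etherification of the 2,6-dimethoxyphenol with a primary α-bromo ester is the usual entry to the aryloxyacetates used for β-aryl ethers.

Step 3
Reactants: 4 ethyl 2-(4-bromo-2,6-dimethoxyphenoxy)acetate
Product: 5 ethyl 2-[2,6-dimethoxy-4-(trimethylsilylethynyl)phenoxy]acetate
Conditions: Me3SiC≡CH, PdCl2(PPh3)2 (3 mol %), CuI (6 mol %), Et3N–DMF, 80 °C, sealed tube
Reagents that add atoms: trimethylsilylacetylene, C#C[Si](C)(C)C
Why: Sonogashira coupling is routine for 5-bromo-1,2,3-trialkoxybenzenes, and running it on this robust achiral ester keeps the coumarate and aryl silyl ethers away from any later ethynylation or alkyne unmasking.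

Step 4
Reactants: 5 ethyl 2-[2,6-dimethoxy-4-(trimethylsilylethynyl)phenoxy]acetate
Product: 6 2-(4-ethynyl-2,6-dimethoxyphenoxy)acetic acid
Conditions: LiOH, THF–MeOH–H2O, 23 °C; then 1 M HCl
Reagents that add atoms: lithium hydroxide, [Li+].[OH-]
Why: Hydroxide saponifies the ester and protodesilylates the alkynylsilane in one operation, which is safe here because no base-labile group is present yet.

Step 5
Reactants: 6 2-(4-ethynyl-2,6-dimethoxyphenoxy)acetic acid; 7 (R)-4-benzyloxazolidin-2-one
Product: 9 (4R)-4-benzyl-3-[2-(4-ethynyl-2,6-dimethoxyphenoxy)acetyl]oxazolidin-2-one, via mixed pivalic anhydride 8 (not isolated)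
Conditions: PivCl, Et3N, THF, −20 °C; then LiCl, 7, −20 → 23 °C
Reagents that add atoms: pivaloyl chloride, CC(C)(C)C(=O)Cl (its acyl group is present only in 8)
Why: Mixed-anhydride N-acylation under LiCl/Et3N conditions needs no strong base, so the alkyne C–H is left alone, and the oxazolidinone attacks the less hindered aryloxyacetyl carbonyl of 8.

Step 6
Reactants: 9 (4R)-4-benzyl-3-[2-(4-ethynyl-2,6-dimethoxyphenoxy)acetyl]oxazolidin-2-one; 2 4-(TBS-oxy)-3-methoxybenzaldehyde
Product: 12 (4R)-4-benzyl-3-[(2R,3S)-3-[4-(TBS-oxy)-3-methoxyphenyl]-2-(4-ethynyl-2,6-dimethoxyphenoxy)-3-hydroxypropanoyl]oxazolidin-2-one (syn adduct), via dibutylboron (Z)-enolate 10 (not isolated), via dibutylboron aldolate 11 (not isolated)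
Conditions: Bu2BOTf, iPr2NEt, CH2Cl2, −78 → 0 °C; 2, −78 → 0 °C; then pH 7 buffer, MeOH, 30% H2O2, 0 °C
Reagents that add atoms: dibutylboron triflate, CCCCB(CCCC)OS(=O)(=O)C(F)(F)F (its boron unit is present only in 10 and 11)
Why: In this Evans boron syn-aldol, known for aryloxyacetyl oxazolidinones with alkoxybenzaldehydes, the (Z)-enolate reacts through a Zimmerman–Traxler chair on the face away from the benzyl group, which sets Cβ in its final spatial arrangement (2R here, βS once the carbonyl is reduced) and Cα as S, the syn (threo) pair.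

Step 7
Reactants: 12 syn aldol adduct
Product: 13 (1S,2S)-1-[4-(TBS-oxy)-3-methoxyphenyl]-2-(4-ethynyl-2,6-dimethoxyphenoxy)propane-1,3-diol (threo diol)
Conditions: LiBH4, MeOH (1 equiv), THF, 0 °C
Reagents that add atoms: none
Why: Reductive cleavage of the imide at its exocyclic carbonyl is standard for such adducts, touches neither stereocentre nor the alkyne and returns the auxiliary.

Step 8
Reactants: 14 p-coumaric acid
Product: 16 (E)-3-[4-(TBS-oxy)phenyl]acrylic acid, via bis-silylated coumarate 15 (not isolated)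
Conditions: TBSCl (2.3 equiv), imidazole, DMF, 23 °C; then AcOH–THF–H2O, 23 °C
Reagents that add atoms: tert-butyldimethylsilyl chloride, CC(C)(C)[Si](C)(C)Cl
Why: Both acidic hydroxyls are silylated, and the much more labile silyl ester is then hydrolysed selectively while the aryl silyl ether and the E-alkene stay intact.

Step 9
Reactants: 13 threo diol; 16 (E)-3-[4-(TBS-oxy)phenyl]acrylic acid
Product: 17 (2S,3S)-3-[4-(TBS-oxy)-3-methoxyphenyl]-2-(4-ethynyl-2,6-dimethoxyphenoxy)-3-hydroxypropyl (E)-3-[4-(TBS-oxy)phenyl]acrylate (threo γ-ester)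
Conditions: DCC, DMAP (cat.), CH2Cl2, −10 → 0 °C, 1 equiv of 16
Reagents that add atoms: none
Why: In this Steglich esterification the primary γ-hydroxyl outruns the secondary benzylic hydroxyl, which is crowded by the neighbouring aryloxy-bearing carbon.

Step 10
Reactants: 17 threo γ-ester
Product: 18 (2S,3R)-3-[4-(TBS-oxy)-3-methoxyphenyl]-3-(2-chloroacetoxy)-2-(4-ethynyl-2,6-dimethoxyphenoxy)propyl (E)-3-[4-(TBS-oxy)phenyl]acrylate (erythro α-chloroacetate)
Conditions: ClCH2CO2H, PPh3, DIAD, toluene, 0 → 23 °C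
Reagents that add atoms: chloroacetic acid, OC(=O)CCl
Why: Mitsunobu inversion, known for the threo-to-erythro switch of β-aryl ether benzylic alcohols, replaces the oxyphosphonium group by chloroacetate in an SN2 step and so turns Cα from S to R; the acidic nucleophile and non-polar solvent disfavour ionisation, and because Cβ is untouched any leakage appears only as a separable diastereomer.

Step 11
Reactants: 18 erythro α-chloroacetate
Product: 19 (2S,3R)-3-[4-(TBS-oxy)-3-methoxyphenyl]-2-(4-ethynyl-2,6-dimethoxyphenoxy)-3-hydroxypropyl (E)-3-[4-(TBS-oxy)phenyl]acrylate (erythro alcohol)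
Conditions: thiourea, 2,6-lutidine, THF–EtOH, 40 °C
Reagents that add atoms: none
Why: Thiourea is alkylated at the C–Cl bond and then cyclises onto that ester carbonyl alone, so the alcohol is released by acyl–oxygen cleavage with retention at Cα and the coumarate, which lacks such a handle, stays in place.

Step 12
Reactants: 19 erythro alcohol
Product: 20 (2S,3R)-3-(TBS-oxy)-3-[4-(TBS-oxy)-3-methoxyphenyl]-2-(4-ethynyl-2,6-dimethoxyphenoxy)propyl (E)-3-[4-(TBS-oxy)phenyl]acrylate (tris-silyl arylalkyne)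
Conditions: TBSOTf, 2,6-lutidine, CH2Cl2, −78 → 0 °C
Reagents that add atoms: tert-butyldimethylsilyl triflate, CC(C)(C)[Si](C)(C)OS(=O)(=O)C(F)(F)F
Why: Silyl triflate with lutidine is the standard way to cap a hindered secondary alcohol, and the cap prevents acyl migration and capture of acylpalladium by this hydroxyl in step 15.

Step 13
Reactants: 21 phloroglucinol
Product: 22 3,5-bis(TBS-oxy)phenol
Conditions: TBSCl (2 equiv), imidazole, DMF, 0 → 23 °C; chromatography
Reagents that add atoms: tert-butyldimethylsilyl chloride, CC(C)(C)[Si](C)(C)Cl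
Why: Partial silylation of the threefold-symmetric triol can give only one bis-ether, which is separable from the mono- and tris-ethers, and both of those can be recycled.

Step 14
Reactants: 22 3,5-bis(TBS-oxy)phenol
Product: 23 3,5-bis(TBS-oxy)-2-iodophenol
Conditions: NIS (1 equiv), CH2Cl2, −20 → 0 °C, dark
Reagents that add atoms: N-iodosuccinimide, O=C1CCC(=O)N1I
Why: In this electrophilic aromatic iodination the two equivalent positions between OH and O-TBS are as activated as the third free position but much less crowded than that site between two O-TBS groups, so iodine should enter ortho to the free phenol.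

Step 15
Reactants: 20 tris-silyl arylalkyne; 23 3,5-bis(TBS-oxy)-2-iodophenol
Product: 26 penta-O-TBS target (5,7-bis(TBS-oxy)flavone carrying the complete silylated side chain), via 2-hydroxyaryl ynone 24 (not isolated), via (E)-diethylamino enone 25 (not isolated)
Conditions: PdCl2(PPh3)2 (5 mol %), CO (10 bar), Et2NH–THF, 60 °C, no copper salt, slight excess of 23
Reagents that add atoms: carbon monoxide, [C-]#[O+]; diethylamine, CCNCC (present only in 25)
Why: The precatalyst is reduced in the flask to zerovalent palladium, which adds oxidatively to the C–I bond of 23; migration of the aryl group onto bound CO makes C4a–C4, and the amine-deprotonated alkyne 20 replaces iodide on the aroylpalladium centre so that reductive elimination makes C4–C3 and sets ynone 24 free. Conjugate addition of Et2NH at C2 converts 24 into enaminone 25, whose C2 is attacked by the neighbouring phenol oxygen with expulsion of the amine (O1–C2), so ring C arises by an addition–elimination that amounts to a 6-endo closure. The closest known reaction type is the palladium-catalysed carbonylative Sonogashira annulation of 2-iodophenols with terminal arylalkynes to flavones. No stereocentre is formed, and Cα and Cβ lie far from the reacting atoms and next to no carbonyl group, so the mild amine base cannot epimerise them. The step needs CO uptake to beat direct aryl–alkyne coupling (helped by CO pressure and the absence of copper), six- over five-membered closure (in 25 only C2 is electrophilic, which excludes the aurone mode), and reaction at the terminal alkyne rather than the coumarate alkene (a 1,2-disubstituted conjugated alkene inserts far more slowly than a terminal alkyne is palladated). Both oxygens ortho to C4a lead to the same 5,7-dioxygenated chromone, so silyl scrambling between them would be harmless.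

Step 16
Reactants: 26 penta-O-TBS target
Product: 27 target
Conditions: Et3N·3HF (excess), THF–MeCN, 23 → 40 °C
Reagents that add atoms: none
Why: Mildly acidic fluoride cleaves the four aryl and the one benzylic Si–O bonds by Si–F formation and avoids the basic phenoxide conditions that would invite quinone methide formation, ester cleavage or acyl migration, so both stereocentres and the coumarate should survive.

**Compound list**
1 | vanillin | COc1cc(C=O)ccc1O | starting material
2 | 4-(TBS-oxy)-3-methoxybenzaldehyde | COc1cc(C=O)ccc1O[Si](C)(C)C(C)(C)C | intermediate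
3 | 4-bromo-2,6-dimethoxyphenol | COc1cc(Br)cc(OC)c1O | starting material
4 | ethyl 2-(4-bromo-2,6-dimethoxyphenoxy)acetate | CCOC(=O)COc1c(OC)cc(Br)cc1OC | intermediate
5 | ethyl 2-[2,6-dimethoxy-4-(trimethylsilylethynyl)phenoxy]acetate | CCOC(=O)COc1c(OC)cc(C#C[Si](C)(C)C)cc1OC | intermediate
6 | 2-(4-ethynyl-2,6-dimethoxyphenoxy)acetic acid | OC(=O)COc1c(OC)cc(C#C)cc1OC | intermediate
7 | (R)-4-benzyloxazolidin-2-one | O=C1N[C@H](Cc2ccccc2)CO1 | starting material
8 | 2-(4-ethynyl-2,6-dimethoxyphenoxy)acetic pivalic anhydride | CC(C)(C)C(=O)OC(=O)COc1c(OC)cc(C#C)cc1OC | intermediate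
9 | (4R)-4-benzyl-3-[2-(4-ethynyl-2,6-dimethoxyphenoxy)acetyl]oxazolidin-2-one | O=C(COc1c(OC)cc(C#C)cc1OC)N2[C@H](Cc3ccccc3)COC2=O | intermediate
10 | dibutylboron (Z)-enolate of 9 | CCCCB(CCCC)O/C(=C\Oc1c(OC)cc(C#C)cc1OC)N2[C@H](Cc3ccccc3)COC2=O | intermediate
11 | dibutylboron aldolate of 12 | COc1cc([C@H](OB(CCCC)CCCC)[C@H](C(=O)N2[C@H](Cc3ccccc3)COC2=O)Oc4c(OC)cc(C#C)cc4OC)ccc1O[Si](C)(C)C(C)(C)C | intermediate
12 | syn aldol adduct, (4R,2'R,3'S) | COc1cc([C@H](O)[C@H](C(=O)N2[C@H](Cc3ccccc3)COC2=O)Oc4c(OC)cc(C#C)cc4OC)ccc1O[Si](C)(C)C(C)(C)C | intermediate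
13 | threo diol, (αS,βS) | COc1cc([C@H](O)[C@H](CO)Oc2c(OC)cc(C#C)cc2OC)ccc1O[Si](C)(C)C(C)(C)C | intermediate
14 | p-coumaric acid | O=C(O)/C=C/c1ccc(O)cc1 | starting material
15 | TBS (E)-3-[4-(TBS-oxy)phenyl]acrylate | CC(C)(C)[Si](C)(C)OC(=O)/C=C/c1ccc(O[Si](C)(C)C(C)(C)C)cc1 | intermediate
16 | (E)-3-[4-(TBS-oxy)phenyl]acrylic acid | OC(=O)/C=C/c1ccc(O[Si](C)(C)C(C)(C)C)cc1 | intermediate
17 | threo γ-coumarate, (αS,βS), free α-OH | COc1cc([C@H](O)[C@H](COC(=O)/C=C/c2ccc(O[Si](C)(C)C(C)(C)C)cc2)Oc3c(OC)cc(C#C)cc3OC)ccc1O[Si](C)(C)C(C)(C)C | intermediate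
18 | erythro α-chloroacetate γ-coumarate, (αR,βS) | COc1cc([C@@H](OC(=O)CCl)[C@H](COC(=O)/C=C/c2ccc(O[Si](C)(C)C(C)(C)C)cc2)Oc3c(OC)cc(C#C)cc3OC)ccc1O[Si](C)(C)C(C)(C)C | intermediate
19 | erythro γ-coumarate, (αR,βS), free α-OH | COc1cc([C@@H](O)[C@H](COC(=O)/C=C/c2ccc(O[Si](C)(C)C(C)(C)C)cc2)Oc3c(OC)cc(C#C)cc3OC)ccc1O[Si](C)(C)C(C)(C)C | intermediate
20 | tris-silyl arylalkyne, (αR,βS) | COc1cc([C@@H](O[Si](C)(C)C(C)(C)C)[C@H](COC(=O)/C=C/c2ccc(O[Si](C)(C)C(C)(C)C)cc2)Oc2c(OC)cc(C#C)cc2OC)ccc1O[Si](C)(C)C(C)(C)C | intermediate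
21 | phloroglucinol | Oc1cc(O)cc(O)c1 | starting material
22 | 3,5-bis(TBS-oxy)phenol | Oc1cc(O[Si](C)(C)C(C)(C)C)cc(O[Si](C)(C)C(C)(C)C)c1 | intermediate
23 | 3,5-bis(TBS-oxy)-2-iodophenol | Oc1cc(O[Si](C)(C)C(C)(C)C)cc(O[Si](C)(C)C(C)(C)C)c1I | intermediate
24 | 2-hydroxy-4,6-bis(TBS-oxy)phenyl ynone carrying the side chain | COc1cc([C@@H](O[Si](C)(C)C(C)(C)C)[C@H](COC(=O)/C=C/c2ccc(O[Si](C)(C)C(C)(C)C)cc2)Oc2c(OC)cc(C#CC(=O)c3c(O)cc(O[Si](C)(C)C(C)(C)C)cc3O[Si](C)(C)C(C)(C)C)cc2OC)ccc1O[Si](C)(C)C(C)(C)C | intermediate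
25 | (E)-β-diethylamino enone from 24 | COc1cc([C@@H](O[Si](C)(C)C(C)(C)C)[C@H](COC(=O)/C=C/c2ccc(O[Si](C)(C)C(C)(C)C)cc2)Oc2c(OC)cc(/C(=C\C(=O)c3c(O)cc(O[Si](C)(C)C(C)(C)C)cc3O[Si](C)(C)C(C)(C)C)N(CC)CC)cc2OC)ccc1O[Si](C)(C)C(C)(C)C | intermediate
26 | penta-O-TBS target | COc1cc([C@@H](O[Si](C)(C)C(C)(C)C)[C@H](COC(=O)/C=C/c2ccc(O[Si](C)(C)C(C)(C)C)cc2)Oc2c(OC)cc(-c3cc(=O)c4c(O[Si](C)(C)C(C)(C)C)cc(O[Si](C)(C)C(C)(C)C)cc4o3)cc2OC)ccc1O[Si](C)(C)C(C)(C)C | intermediate
27 | target CNP0264527.1 | COc1cc([C@@H](O)[C@H](COC(=O)/C=C/c2ccc(O)cc2)Oc2c(OC)cc(-c3cc(=O)c4c(O)cc(O)cc4o3)cc2OC)ccc1O | target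

Total step count: 16.
Longest linear sequence: 12 (steps 2, 3, 4, 5, 6, 7, 9, 10, 11, 12, 15, 16).

**Steps most likely to fail**

Step 15.
- Risk: oxidative addition and alkynylation at an aryl iodide that is electron-rich and flanked by two oxygen substituents may be slow. Capture of the aroylpalladium species by Et2NH, coupling without CO uptake, or early loss of aryl silyl groups could then compete.
- Fallback (sets out from 20, comes back at 27): the C4a–C4 bond is bought instead of made. Commercial 2,4,6-trihydroxybenzoic acid is persilylated (TBSCl, imidazole, DMF) to TBS 2,4,6-tris(TBS-oxy)benzoate F1. The silyl ester is converted with (COCl)2 and catalytic DMF into 2,4,6-tris(TBS-oxy)benzoyl chloride F2. An acyl Sonogashira coupling of F2 with 20 (PdCl2(PPh3)2, CuI, Et3N, THF, 23 °C) gives the hexa-O-silyl ynone F3. Et2NH adds to it to give the hexa-O-silyl enaminone F4. Et3N·3HF then frees all hydroxyl groups, an ortho phenol displaces the amine, and 27 results directly.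

Step 10.
- Risk: ionisation of the electron-rich benzylic oxyphosphonium ion (incomplete inversion) or elimination towards the aryl enol ether may erode the erythro series.
- Fallback (sets out from 17, comes back at 19): inversion by oxidation and reduction. Dess–Martin oxidation of 17 in CH2Cl2 gives the (βS)-configured α-ketone F5. It is handled without base because the γ-acyloxy group lies β to the new ketone. Zn(BH4)2 in Et2O at −40 °C then reduces it under Cram chelate control, with zinc held between the ketone oxygen and the β-aryloxy oxygen and hydride delivered from the side of the Cβ hydrogen. This should give the anti alcohol 19.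

Step 16.
- Risk: cleavage of the crowded benzylic silyl ether may be sluggish. The prolonged exposure then needed could allow benzylic ionisation of the liberated p-hydroxybenzyl system (epimerisation at Cα) or migration of the coumarate.
- Fallback (sets out from 19, comes back at 27): Cα–OH is carried unprotected. Alcohol 19 is submitted with 23 to the conditions of step 15. It should pass through the tetra-O-silyl ynone F6 and the tetra-O-silyl enaminone F7 to the tetra-O-silyl flavone with free α-hydroxyl F8. Migration of the ester from the primary to the secondary oxygen is thermodynamically disfavoured. Only aryl silyl ethers then remain; these are far more labile and should fall to TBAF buffered with AcOH in THF at 0 °C, giving 27.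

**Further compounds**
F1 | step 15 | TBS 2,4,6-tris(TBS-oxy)benzoate | CC(C)(C)[Si](C)(C)OC(=O)c1c(O[Si](C)(C)C(C)(C)C)cc(O[Si](C)(C)C(C)(C)C)cc1O[Si](C)(C)C(C)(C)C
F2 | step 15 | 2,4,6-tris(TBS-oxy)benzoyl chloride | ClC(=O)c1c(O[Si](C)(C)C(C)(C)C)cc(O[Si](C)(C)C(C)(C)C)cc1O[Si](C)(C)C(C)(C)C
F3 | step 15 | hexa-O-silyl ynone | COc1cc([C@@H](O[Si](C)(C)C(C)(C)C)[C@H](COC(=O)/C=C/c2ccc(O[Si](C)(C)C(C)(C)C)cc2)Oc2c(OC)cc(C#CC(=O)c3c(O[Si](C)(C)C(C)(C)C)cc(O[Si](C)(C)C(C)(C)C)cc3O[Si](C)(C)C(C)(C)C)cc2OC)ccc1O[Si](C)(C)C(C)(C)C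
F4 | step 15 | hexa-O-silyl enaminone, (E)-β-diethylamino enone | COc1cc([C@@H](O[Si](C)(C)C(C)(C)C)[C@H](COC(=O)/C=C/c2ccc(O[Si](C)(C)C(C)(C)C)cc2)Oc2c(OC)cc(/C(=C\C(=O)c3c(O[Si](C)(C)C(C)(C)C)cc(O[Si](C)(C)C(C)(C)C)cc3O[Si](C)(C)C(C)(C)C)N(CC)CC)cc2OC)ccc1O[Si](C)(C)C(C)(C)C
F5 | step 10 | (βS)-α-ketone, (2S)-3-[4-(TBS-oxy)-3-methoxyphenyl]-2-(4-ethynyl-2,6-dimethoxyphenoxy)-3-oxopropyl (E)-3-[4-(TBS-oxy)phenyl]acrylate | COc1cc(C(=O)[C@H](COC(=O)/C=C/c2ccc(O[Si](C)(C)C(C)(C)C)cc2)Oc2c(OC)cc(C#C)cc2OC)ccc1O[Si](C)(C)C(C)(C)C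
F6 | step 16 | tetra-O-silyl ynone with free α-hydroxyl | COc1cc([C@@H](O)[C@H](COC(=O)/C=C/c2ccc(O[Si](C)(C)C(C)(C)C)cc2)Oc2c(OC)cc(C#CC(=O)c3c(O)cc(O[Si](C)(C)C(C)(C)C)cc3O[Si](C)(C)C(C)(C)C)cc2OC)ccc1O[Si](C)(C)C(C)(C)C
F7 | step 16 | tetra-O-silyl enaminone with free α-hydroxyl | COc1cc([C@@H](O)[C@H](COC(=O)/C=C/c2ccc(O[Si](C)(C)C(C)(C)C)cc2)Oc2c(OC)cc(/C(=C\C(=O)c3c(O)cc(O[Si](C)(C)C(C)(C)C)cc3O[Si](C)(C)C(C)(C)C)N(CC)CC)cc2OC)ccc1O[Si](C)(C)C(C)(C)C
F8 | step 16 | tetra-O-silyl flavone with free α-hydroxyl | COc1cc([C@@H](O)[C@H](COC(=O)/C=C/c2ccc(O[Si](C)(C)C(C)(C)C)cc2)Oc2c(OC)cc(-c3cc(=O)c4c(O[Si](C)(C)C(C)(C)C)cc(O[Si](C)(C)C(C)(C)C)cc4o3)cc2OC)ccc1O[Si](C)(C)C(C)(C)C
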